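## Structural features

The target is a C25 acid built on a single ring, a 3,6-dihydro-2H-pyran (O1, C2, C3, C4=C5, C6). C2 carries a 2-propenoic acid unit through its α-carbon, and C5 carries a sixteen-carbon (3E,7E)-4,8,12-trimethyltrideca-3,7,11-trienyl (homofarnesyl) chain. C2 is the only stereocentre and is (R) (O1 > propenyl carbon > C3 > H), so no relative configuration has to be controlled. That centre is α to the ring oxygen, allylic to the exocyclic methylene and γ to the carboxyl group, which makes its hydrogen and the C2–O1 bond the sensitive points under base and Lewis acid. The α-substituted acrylic acid is a Michael acceptor and polymerisable. The tail holds three trisubstituted alkenes, two of them stereogenic (E), in a skipped 1,5-diene array that cyclises in acid and reacts with electrophilic oxidants. The ring is easy to make; the real difficulty is joining a polar, chiral head to a long polyene tail without moving or isomerising any of the five alkenes, and carrying the carboxyl carbon through organometallic chemistry. The key step exploits the fact that C1′–C2′ is the central single bond of the 1,5-diene C4=C5–C1′–C2′–C3′=C4′. C1′ is allylic to the ring alkene and C2′ to the first chain alkene, so both can be primary allylic halides, and reductive metalation of one lets two like-polarity fragments be joined there.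

## Logic of the disconnections

18 to 15 (through 17 and 16): no skeletal bond is cut. The carboxyl carbon is stepped down to the aldehyde and alcohol levels and then masked as a silyl ether. This is done because an acrylate or enal would be attacked by an allylbarium, whereas 15 holds only ethers and alkenes. The forward demand is an oxidation selective for one allylic alcohol beside four other alkenes that does not let the exocyclic alkene slip into conjugation with O1.

15 to 13 and 11 (through 14): the C1′–C2′ bond is cut. Both carbons are primary and allylic, and the cut divides the molecule into a C15 tail that is one step from a commercial alcohol and a nine-carbon chiral head. No ring and no stereocentre is involved. The forward step must be α-selective at both allyl termini, keep the 2E geometry, and favour cross- over homo-coupling.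

13 to 12: the C–Cl bond is traced to the allylic alcohol. The forward chlorination must not transpose the allyl system.

11 to 9 (through 10): the C–Br bond is traced to C–OH and then to a conjugated ester. The ester is the level at which the ring-forming partner is commercial. The forward demand is clean 1,2-reduction and a neutral bromination that leaves the silyl ether alone.

9 to 8: the ring alkene C4=C5 is cut by a metathesis transform. This opens the ring to a triene ether and places the trisubstituted alkene exactly where the chain must later attach. The forward step must close on the acrylate olefin and ignore the other 1,1-disubstituted olefin.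

8 to 6 and 7: the O1–C6 ether bond is cut. The stereocentre is untouched because its C–O bond stays intact. The forward alkylation needs a secondary alkoxide next to a silyl ether, so the silyl group must not migrate.

6 to 3 and 4 (through 5): the C2–C3 bond is cut. This is the only stereogenic step, and it reduces the head to a non-enolisable enal and an allylboronate. The forward demand is high facial selectivity at the aldehyde.

3 to 2 to 1: the aldehyde is traced to the alcohol and the silyl ether to a symmetric diol. The forward demand is monosilylation of one of two equivalent hydroxyl groups.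

## Other disconnections considered

Alternative 1: The cut is the ring bond C5–C6, with C6 traced back to a one-carbon acetal on the C2 oxygen.
- Forward step: the open-chain (Z)-vinylsilane methoxymethyl ether A1 already carries the whole tail and a silyl-protected hydroxymethyl group at C2. SnCl4 would ionise the acetal to the O1=C6 oxocarbenium ion, the silicon-bearing carbon C5 would attack C6, and loss of silicon from the β-silyl cation at C4 would leave the alkene at C4–C5, giving A2.
- In favour: the position of the ring alkene is dictated by silicon and is as secure as in the metathesis of the chosen plan, a point of equality. The stereocentre could come from the chiral pool instead of a catalytic asymmetric reaction, a point on which this alternative is better. No ruthenium or barium chemistry is needed.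
- Against: a strong Lewis acid and an oxocarbenium ion are the usual triggers of cation–olefin cyclisation, and the three trisubstituted alkenes of the tail are at least as nucleophilic as the vinylsilane. The trisubstituted vinylsilane must be made with defined geometry on a C16 chain. A2 has only one carbon at C2, so five or more further steps would be needed, passing C2 through an epimerisable α-alkoxy carbonyl stage.
- Comparison: structurally it is linear, with the tail in place before the ring, where the chosen plan joins two finished fragments. Mechanistically it is cationic where the chosen plan is carbanionic, and the polyene tolerates the latter better. In step economy the chosen plan needs three steps after its key step against five or more.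

Alternative 2: The cut is the O1–C2 bond.
- Forward step: the racemic Morita–Baylis–Hillman tert-butyl carbonate A3, a (Z)-allylic alcohol with the tail on C5, would be treated with (DHQD)2PHAL or its pseudoenantiomer. The amine adds SN2′ with loss of CO2 and tert-butoxide, which erases the carbinol centre in an allylammonium enoate. The C6 alkoxide then attacks C2 in a second SN2′ step that closes the ring, sets C2 under catalyst control and restores the exocyclic methylene, giving A4.
- In favour: both enantiomers of the substrate converge, ring closure and stereogenesis are one event, and the acrylate appears at the right oxidation level without a protecting group. Only an ester hydrolysis separates A4 from the target. In steps after the key step (one against three) and in freedom from metals this alternative is better than the chosen plan.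
- Against: A3 requires a stereodefined (Z)-trisubstituted allylic alcohol on the C16 chain and a Morita–Baylis–Hillman reaction of a β,γ-unsaturated aldehyde that tends to slip into conjugation. High enantioselectivity in an intramolecular six-ring O-alkylation of this type is less well founded than in intermolecular cases, and any uncatalysed cyclisation would give racemic material. The final saponification must neither open the ring by SN2′ attack nor move the exocyclic alkene.
- Comparison: both plans are gentle on the polyene, a point of equality. The stereocentre is catalyst-set in both, but in the chosen plan through a closed, well-understood transition state. The alternative is linear and places its least certain step late on the most valuable material; the chosen plan puts its risk in a union of two fragments that are easily remade.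

Alternative 3: The cut is C2–C3, paired with a C–O bond to the carbon that becomes C5.
- Forward step: the dioxanone A5, with vinyl and tail on its tertiary carbon C6, would be converted into its silyl ketene acetal with an amide base and a chlorosilane. This rearranges through the boat-like arrangement forced by the ring: C2–C3 forms, the tertiary allylic C–O bond breaks, and acid A6 results with the alkene at C4–C5. By the suprafacial course, (R)-A5 should give (R)-A6.
- In favour: a concerted sigmatropic step with transfer of chirality is the most predictable stereochemical event of the four plans, and here the alternative is better than the catalyst-controlled allylboration of the chosen plan. It tolerates the polyene, needs no transition metal and fixes the ring alkene as securely as metathesis.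
- Against: the stereochemical burden moves to a tertiary carbinol carbon bearing vinyl, the tail and CH2O, which is harder to obtain enantioenriched than a secondary allylic alcohol. A6 lacks the methylene-bearing carbon, so the carboxyl group must be rebuilt into a 1-carboxyvinyl group in four or five steps through an epimerisable α-alkoxy ketone stage.
- Comparison: structurally it is linear with the tail present from the start. Mechanistically it is cleaner at the key step. In step economy it is longer both before and after the key step (four to five steps after, against three).

Key step: step 9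

Assumption: the (R)-configured phosphoric acid of step 3 is taken to direct the allyl group to the Re face of the aldehyde, as it does with aryl and conjugated aldehydes; if the sense were opposite, its enantiomer would be used with no other change.

Remark on the precursor: the oxygen that becomes the carboxyl group is carried as a triisopropylsilyl ether. A tert-butyldimethylsilyl ether would serve in the coupling itself but is more prone to 1,5 O-to-O migration when the neighbouring secondary alkoxide is formed in step 4.

Remark on the structures: all descriptors were re-derived. C2 stays (R) in 5, 6, 8 to 11 and 15 to 18, because the order O > propenyl carbon > CH2 > H never changes and the C2–O bond is never broken.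

## Steps

Step 1
Reactants: 1 2-methylenepropane-1,3-diol
Product: 2 2-{[(triisopropylsilyl)oxy]methyl}prop-2-en-1-ol
Conditions: NaH (1.0 equiv), THF, 0 °C to rt; then i-Pr3SiCl (1.0 equiv), rt
Reagents that add atoms: chlorotriisopropylsilane, CC(C)[Si](Cl)(C(C)C)C(C)C
Why: One equivalent of NaH gives a poorly soluble monosodium alkoxide that is silylated once, so the symmetric diol should be monoprotected well beyond the statistical level (O-silylation of a monoalkoxide). The triisopropylsilyl group resists O-to-O migration and survives every later step until fluoride.

Step 2
Reactants: 2 2-{[(triisopropylsilyl)oxy]methyl}prop-2-en-1-ol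
Product: 3 2-{[(triisopropylsilyl)oxy]methyl}prop-2-enal
Conditions: activated MnO2 (15 equiv), CH2Cl2, rt
Reagents that add atoms: none
Why: Activated MnO2 oxidises the primary allylic alcohol to the enal on the solid surface under neutral conditions, without over-oxidation and without touching the silyl ether (allylic oxidation).

Step 3
Reactants: 3 2-{[(triisopropylsilyl)oxy]methyl}prop-2-enal; 4 allylboronic acid pinacol ester (2-allyl-4,4,5,5-tetramethyl-1,3,2-dioxaborolane)
Product: 6 (3R)-2-{[(triisopropylsilyl)oxy]methyl}hexa-1,5-dien-3-ol, via pinacol borate ester 5 (not isolated)
Conditions: (R)-TRIP phosphoric acid [(R)-3,3′-bis(2,4,6-triisopropylphenyl)-1,1′-binaphthyl-2,2′-diyl hydrogen phosphate] (5 mol%), toluene, −30 °C; then aq. NaHCO3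
Reagents that add atoms: none
Why: Brønsted acid-catalysed asymmetric allylboration through a closed chair (Zimmerman–Traxler) transition state in which the acid hydrogen-bonds to a boronate oxygen; the (R)-acid is expected to expose the Re face of the aldehyde, which sets C2 as (R), and borate 5 is hydrolysed on work-up. The aldehyde cannot enolise and reacts by 1,2-addition, so the acrolein alkene is kept as the future exocyclic methylene.

Step 4
Reactants: 6 (3R)-2-{[(triisopropylsilyl)oxy]methyl}hexa-1,5-dien-3-ol; 7 methyl 2-(bromomethyl)acrylate
Product: 8 methyl 2-({[(3R)-2-{[(triisopropylsilyl)oxy]methyl}hexa-1,5-dien-3-yl]oxy}methyl)prop-2-enoate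
Conditions: NaH (1.2 equiv), THF, 0 °C; then 7 (1.3 equiv), 0 °C to rt
Reagents that add atoms: none
Why: Williamson etherification with an activated allylic bromide; direct SN2 and SN2′ addition–elimination lead to the same ether, and the C–O bond at the stereocentre is not broken, so the configuration is retained. The bulky silyl group should keep the sodium alkoxide from taking silicon from the neighbouring oxygen.

Step 5
Reactants: 8 methyl 2-({[(3R)-2-{[(triisopropylsilyl)oxy]methyl}hexa-1,5-dien-3-yl]oxy}methyl)prop-2-enoate
Product: 9 methyl (6R)-6-{3-[(triisopropylsilyl)oxy]prop-1-en-2-yl}-5,6-dihydro-2H-pyran-3-carboxylate (C6 of this name is C2 of the target numbering)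
Conditions: second-generation Grubbs catalyst RuCl2(=CHPh)(H2IMes)(PCy3) (5 mol%), CH2Cl2 (0.01 M), 40 °C
Reagents that add atoms: none
Why: Ring-closing metathesis: the ruthenium carbene loads at the only monosubstituted alkene and closes on the acrylate olefin to give the six-membered ring with the trisubstituted C4=C5 bond and loss of ethene. Closure on the silyloxymethyl-substituted olefin would require a cyclobutene and is not expected.

Step 6
Reactants: 9 methyl (6R)-6-{3-[(triisopropylsilyl)oxy]prop-1-en-2-yl}-5,6-dihydro-2H-pyran-3-carboxylate
Product: 10 [(6R)-6-{3-[(triisopropylsilyl)oxy]prop-1-en-2-yl}-5,6-dihydro-2H-pyran-3-yl]methanol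
Conditions: i-Bu2AlH (2.5 equiv), CH2Cl2, −78 °C; aq. KNaC4H4O6 (potassium sodium tartrate)
Reagents that add atoms: none
Why: 1,2-Reduction of the conjugated ester by i-Bu2AlH at low temperature should give the primary allylic alcohol and leave the silyl ether, both alkenes and C2 untouched.

Step 7
Reactants: 10 [(6R)-6-{3-[(triisopropylsilyl)oxy]prop-1-en-2-yl}-5,6-dihydro-2H-pyran-3-yl]methanol
Product: 11 (2R)-5-(bromomethyl)-2-{3-[(triisopropylsilyl)oxy]prop-1-en-2-yl}-3,6-dihydro-2H-pyran
Conditions: CBr4 (1.3 equiv), PPh3 (1.4 equiv), CH2Cl2, 0 °C
Reagents that add atoms: carbon tetrabromide, BrC(Br)(Br)Br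
Why: Appel bromination: bromide displaces the alkoxyphosphonium group at the primary carbon (SN2) under neutral conditions, so the silyl ether is kept and the ring alkene is not transposed. The bromide would be used at once in step 9.

Step 8
Reactants: 12 (2E,6E)-farnesol
Product: 13 (2E,6E)-farnesyl chloride
Conditions: NCS (1.2 equiv), Me2S (1.3 equiv), CH2Cl2, −40 to 0 °C
Reagents that add atoms: N-chlorosuccinimide, ClN1C(=O)CCC1=O
Why: Corey–Kim chlorination: chloride displaces the alkoxysulfonium group at the primary carbon below 0 °C, which avoids allylic transposition and keeps the 2E geometry. Fresh preparation secures the titre needed for the metalation.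

Step 9
Reactants: 13 (2E,6E)-farnesyl chloride; 11 (2R)-5-(bromomethyl)-2-{3-[(triisopropylsilyl)oxy]prop-1-en-2-yl}-3,6-dihydro-2H-pyran
Product: 15 (2R)-2-{3-[(triisopropylsilyl)oxy]prop-1-en-2-yl}-5-[(3E,7E)-4,8,12-trimethyltrideca-3,7,11-trien-1-yl]-3,6-dihydro-2H-pyran, via farnesylbarium chloride 14 (not isolated)
Conditions: BaI2 (2.1 equiv), lithium biphenylide (4.0 equiv), THF, rt, 30 min; 13 (2.2 equiv), −78 °C, 30 min; then 11 (1.0 equiv), THF, −78 °C; aq. NH4Cl
Reagents that add atoms: none
Why: Finely divided zerovalent barium, formed from BaI2 and two equivalents of lithium biphenylide, inserts into the C–Cl bond of 13 at −78 °C by two single-electron transfers and gives 14, a σ-allyl organometallic that at this temperature should neither shift the metal to C3 nor lose the 2E geometry. The α-carbon of 14 then displaces bromide from the CH2Br carbon of 11 in a direct substitution, forming C1′–C2′ and divalent barium halide. The closest known reaction type is the α,α′-selective, geometry-retentive cross-coupling of allylbarium reagents with allylic halides to give 1,5-dienes. No ring is closed and no stereocentre is formed; C2 lies four bonds from the reacting carbon and has no acidifying carbonyl group beside it, so it should be unaffected. The step needs α- over γ-attack at both termini, retention of the E alkene and cross- over homo-coupling. On the nucleophile the α-preference is intrinsic to allylbarium at low temperature; on the electrophile the γ-carbon C4 is ring-embedded and attack there would force an exocyclic alkene, so the unhindered primary carbon should be preferred. Cross-selectivity is secured by consuming all zerovalent barium with a slight excess of 13 before 11 is added, so that 11 meets only 14, and by the low temperature, at which halogen–metal exchange should be slow compared with substitution. Substrate 11 offers only ethers and alkenes, neither an acidic hydrogen nor a Michael acceptor.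

Step 10
Reactants: 15 (2R)-2-{3-[(triisopropylsilyl)oxy]prop-1-en-2-yl}-5-[(3E,7E)-4,8,12-trimethyltrideca-3,7,11-trien-1-yl]-3,6-dihydro-2H-pyran
Product: 16 2-{(2R)-5-[(3E,7E)-4,8,12-trimethyltrideca-3,7,11-trien-1-yl]-3,6-dihydro-2H-pyran-2-yl}prop-2-en-1-ol
Conditions: Bu4NF (1.5 equiv), THF, 0 °C to rt
Reagents that add atoms: none
Why: Fluoride cleaves the Si–O bond (desilylation) and releases the primary allylic alcohol without affecting anything else in 15. The polar product should separate easily from biphenyl and hydrocarbon by-products carried over from step 9.

Step 11
Reactants: 16 2-{(2R)-5-[(3E,7E)-4,8,12-trimethyltrideca-3,7,11-trien-1-yl]-3,6-dihydro-2H-pyran-2-yl}prop-2-en-1-ol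
Product: 17 2-{(2R)-5-[(3E,7E)-4,8,12-trimethyltrideca-3,7,11-trien-1-yl]-3,6-dihydro-2H-pyran-2-yl}prop-2-enal
Conditions: activated MnO2 (20 equiv), CH2Cl2, rt
Reagents that add atoms: none
Why: MnO2 oxidises only the allylic alcohol and gives the 2-substituted propenal under neutral conditions (allylic oxidation). This avoids base-induced migration of the exocyclic alkene into conjugation with O1 and leaves C2 intact.

Step 12
Reactants: 17 2-{(2R)-5-[(3E,7E)-4,8,12-trimethyltrideca-3,7,11-trien-1-yl]-3,6-dihydro-2H-pyran-2-yl}prop-2-enal
Product: 18 2-{(2R)-5-[(3E,7E)-4,8,12-trimethyltrideca-3,7,11-trien-1-yl]-3,6-dihydro-2H-pyran-2-yl}prop-2-enoic acid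
Conditions: NaClO2 (3 equiv), NaH2PO4 (4 equiv), 2-methyl-2-butene (30 equiv), t-BuOH/H2O, 0 °C to rt
Reagents that add atoms: sodium chlorite, [Na+].[O-]Cl=O
Why: Pinnick oxidation: chlorous acid adds to the aldehyde and fragments to the acid and HOCl, which the large excess of 2-methyl-2-butene removes before it can attack the trisubstituted alkenes. The weakly acidic buffer should neither epimerise C2 nor move the exocyclic alkene.

## Compound list

1 | 2-methylenepropane-1,3-diol | C=C(CO)CO | starting material
2 | 2-{[(triisopropylsilyl)oxy]methyl}prop-2-en-1-ol | C=C(CO)CO[Si](C(C)C)(C(C)C)C(C)C | intermediate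
3 | 2-{[(triisopropylsilyl)oxy]methyl}prop-2-enal | C=C(C=O)CO[Si](C(C)C)(C(C)C)C(C)C | intermediate
4 | allylboronic acid pinacol ester | C=CCB1OC(C)(C)C(C)(C)O1 | starting material
5 | 4,4,5,5-tetramethyl-2-{[(3R)-2-{[(triisopropylsilyl)oxy]methyl}hexa-1,5-dien-3-yl]oxy}-1,3,2-dioxaborolane (formed in the flask) | C=C(CO[Si](C(C)C)(C(C)C)C(C)C)[C@H](OB1OC(C)(C)C(C)(C)O1)CC=C | intermediate
6 | (3R)-2-{[(triisopropylsilyl)oxy]methyl}hexa-1,5-dien-3-ol | C=C(CO[Si](C(C)C)(C(C)C)C(C)C)[C@H](O)CC=C | intermediate
7 | methyl 2-(bromomethyl)acrylate | C=C(CBr)C(=O)OC | starting material
8 | methyl 2-({[(3R)-2-{[(triisopropylsilyl)oxy]methyl}hexa-1,5-dien-3-yl]oxy}methyl)prop-2-enoate | C=C(CO[Si](C(C)C)(C(C)C)C(C)C)[C@H](OCC(=C)C(=O)OC)CC=C | intermediate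
9 | methyl (6R)-6-{3-[(triisopropylsilyl)oxy]prop-1-en-2-yl}-5,6-dihydro-2H-pyran-3-carboxylate | C=C(CO[Si](C(C)C)(C(C)C)C(C)C)[C@H]1CC=C(C(=O)OC)CO1 | intermediate
10 | [(6R)-6-{3-[(triisopropylsilyl)oxy]prop-1-en-2-yl}-5,6-dihydro-2H-pyran-3-yl]methanol | C=C(CO[Si](C(C)C)(C(C)C)C(C)C)[C@H]1CC=C(CO)CO1 | intermediate
11 | (2R)-5-(bromomethyl)-2-{3-[(triisopropylsilyl)oxy]prop-1-en-2-yl}-3,6-dihydro-2H-pyran | C=C(CO[Si](C(C)C)(C(C)C)C(C)C)[C@H]1CC=C(CBr)CO1 | intermediate
12 | (2E,6E)-farnesol | OC/C=C(\C)CC/C=C(\C)CCC=C(C)C | starting material
13 | (2E,6E)-farnesyl chloride | ClC/C=C(\C)CC/C=C(\C)CCC=C(C)C | intermediate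
14 | (2E,6E)-farnesylbarium chloride (formed in the flask) | Cl[Ba]C/C=C(\C)CC/C=C(\C)CCC=C(C)C | intermediate
15 | (2R)-2-{3-[(triisopropylsilyl)oxy]prop-1-en-2-yl}-5-[(3E,7E)-4,8,12-trimethyltrideca-3,7,11-trien-1-yl]-3,6-dihydro-2H-pyran | C=C(CO[Si](C(C)C)(C(C)C)C(C)C)[C@H]1CC=C(CC/C=C(\C)CC/C=C(\C)CCC=C(C)C)CO1 | intermediate
16 | 2-{(2R)-5-[(3E,7E)-4,8,12-trimethyltrideca-3,7,11-trien-1-yl]-3,6-dihydro-2H-pyran-2-yl}prop-2-en-1-ol | C=C(CO)[C@H]1CC=C(CC/C=C(\C)CC/C=C(\C)CCC=C(C)C)CO1 | intermediate
17 | 2-{(2R)-5-[(3E,7E)-4,8,12-trimethyltrideca-3,7,11-trien-1-yl]-3,6-dihydro-2H-pyran-2-yl}prop-2-enal | C=C(C=O)[C@H]1CC=C(CC/C=C(\C)CC/C=C(\C)CCC=C(C)C)CO1 | intermediate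
18 | 2-{(2R)-5-[(3E,7E)-4,8,12-trimethyltrideca-3,7,11-trien-1-yl]-3,6-dihydro-2H-pyran-2-yl}prop-2-enoic acid | C=C(C(=O)O)[C@H]1CC=C(CC/C=C(\C)CC/C=C(\C)CCC=C(C)C)CO1 | target

## Step count and least certain steps

Total: 12 steps. Longest linear sequence: 11 steps (1 to 18 through steps 1 to 7 and 9 to 12); step 8 is a one-step side branch. Commercial (2E,6E)-farnesyl chloride of good titre could replace step 8.

Step 9 (key step). The likely failures are Wurtz-type homo-coupling of 13 during the metalation, halogen–metal exchange between 14 and 11 that would scramble the partners, attack through the γ-carbon of either allyl unit, and loss of the 2E geometry if the organobarium warms. Fallback with known chemistry, setting out from 13 and 11 and returning at 15: 13 would be treated with PhSO2Na in DMF to give (2E,6E)-farnesyl phenyl sulfone F1. Deprotonation of F1 with n-BuLi in THF at −78 °C and alkylation with 11 would give the coupled sulfone F2 as both epimers at the sulfonyl carbon. Reductive desulfonylation with LiBHEt3 and catalytic PdCl2(dppp) in THF at 0 °C would then give 15. The same C1′–C2′ bond is formed, but with a stabilised carbanion whose α-regiochemistry is fixed by the sulfone, at the cost of two extra steps.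

Step 3. The risk is poor facial discrimination for an α-branched acrolein without a β-substituent, together with an uncatalysed background allylboration that erodes the enantiomeric purity. Fallback, from 3 back to 6: stoichiometric reagent control with B-allyldiisopinocampheylborane made from (−)-α-pinene (from the B-methoxyborane and CH2=CHCH2MgBr), Et2O, −78 °C, then NaOH/H2O2. This reagent is expected to attack the Re face, and the source of asymmetry changes from a catalyst to a chiral allyl donor.

Step 4. The risk is slow alkylation of a hindered secondary alkoxide, which gives time for oxa-Michael oligomerisation of 7 and for residual silyl transfer between the two oxygens. Fallback, from 6 back to 8, without a stoichiometric metal alkoxide: methyl 2-{[(tert-butoxycarbonyl)oxy]methyl}acrylate F3 (one step from commercial methyl 2-(hydroxymethyl)acrylate and di-tert-butyl dicarbonate) would be combined with 6 and catalytic DABCO in toluene at rt. The amine forms an allylammonium enoate with loss of CO2 and tert-butoxide, and the alcohol enters by SN2′ substitution, a known Lewis base-catalysed allylic etherification.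

Step 5. The risk is sluggish closure on the electron-poor 1,1-disubstituted olefin, which would favour intermolecular metathesis at the allyl terminus or hydride-induced migration of the terminal alkene before cyclisation. Fallback, from 6 back to 11, which uses an electronically neutral olefin and bypasses 8, 9 and 10: 6 would be alkylated with excess 3-chloro-2-(chloromethyl)prop-1-ene (NaH, Bu4NI, THF) to give the 2-(chloromethyl)allyl ether F4. Ring-closing metathesis with the same ruthenium catalyst would give the chloromethyl dihydropyran F5, and halide exchange with LiBr in acetone would give 11. This variant is shorter but is held in reserve because the dichloride is a far less reactive electrophile than 7 and an allylic chloride is a less well-tried metathesis substrate.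

## Further compounds

F1 | step 9 | (2E,6E)-farnesyl phenyl sulfone | O=S(=O)(C/C=C(\C)CC/C=C(\C)CCC=C(C)C)c1ccccc1
F2 | step 9 | (2R)-5-[(3E,7E)-2-(phenylsulfonyl)-4,8,12-trimethyltrideca-3,7,11-trien-1-yl]-2-{3-[(triisopropylsilyl)oxy]prop-1-en-2-yl}-3,6-dihydro-2H-pyran, both epimers at the sulfonyl carbon | C=C(CO[Si](C(C)C)(C(C)C)C(C)C)[C@H]1CC=C(CC(/C=C(\C)CC/C=C(\C)CCC=C(C)C)S(=O)(=O)c2ccccc2)CO1
F0 | step 3 | none | none
F3 | step 4 | methyl 2-{[(tert-butoxycarbonyl)oxy]methyl}acrylate | C=C(COC(=O)OC(C)(C)C)C(=O)OC
F4 | step 5 | {[(3R)-3-{[2-(chloromethyl)prop-2-en-1-yl]oxy}-2-methylidenehex-5-en-1-yl]oxy}triisopropylsilane | C=C(CO[Si](C(C)C)(C(C)C)C(C)C)[C@H](OCC(=C)CCl)CC=C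
F5 | step 5 | (2R)-5-(chloromethyl)-2-{3-[(triisopropylsilyl)oxy]prop-1-en-2-yl}-3,6-dihydro-2H-pyran | C=C(CO[Si](C(C)C)(C(C)C)C(C)C)[C@H]1CC=C(CCl)CO1
A1 | alternative 1 | tert-butyl{[(2R,4Z,8E,12E)-2-(methoxymethoxy)-9,13,17-trimethyl-5-(trimethylsilyl)octadeca-4,8,12,16-tetraen-1-yl]oxy}diphenylsilane | CC(C)(C)[Si](c1ccccc1)(c1ccccc1)OC[C@H](OCOC)C/C=C(\[Si](C)(C)C)CC/C=C(\C)CC/C=C(\C)CCC=C(C)C
A2 | alternative 1 | tert-butyl({(2R)-5-[(3E,7E)-4,8,12-trimethyltrideca-3,7,11-trien-1-yl]-3,6-dihydro-2H-pyran-2-yl}methoxy)diphenylsilane | CC(C)(C)[Si](c1ccccc1)(c1ccccc1)OC[C@H]1CC=C(CC/C=C(\C)CC/C=C(\C)CCC=C(C)C)CO1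
A3 | alternative 2 | methyl (5Z,9E,13E)-3-[(tert-butoxycarbonyl)oxy]-6-(hydroxymethyl)-10,14,18-trimethyl-2-methylidenenonadeca-5,9,13,17-tetraenoate, racemic | C=C(C(=O)OC)C(OC(=O)OC(C)(C)C)C/C=C(\CO)CC/C=C(\C)CC/C=C(\C)CCC=C(C)C
A4 | alternative 2 | methyl 2-{(2R)-5-[(3E,7E)-4,8,12-trimethyltrideca-3,7,11-trien-1-yl]-3,6-dihydro-2H-pyran-2-yl}prop-2-enoate | C=C(C(=O)OC)[C@H]1CC=C(CC/C=C(\C)CC/C=C(\C)CCC=C(C)C)CO1
A5 | alternative 3 | (6R)-6-ethenyl-6-[(3E,7E)-4,8,12-trimethyltrideca-3,7,11-trien-1-yl]-1,4-dioxan-2-one | O=C1COC[C@](C=C)(CC/C=C(\C)CC/C=C(\C)CCC=C(C)C)O1
A6 | alternative 3 | (2R)-5-[(3E,7E)-4,8,12-trimethyltrideca-3,7,11-trien-1-yl]-3,6-dihydro-2H-pyran-2-carboxylic acid | OC(=O)[C@H]1CC=C(CC/C=C(\C)CC/C=C(\C)CCC=C(C)C)CO1
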